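**Retrosynthetic overview**
- Endgame: the C3 angelate, C8=CH2 (Wittig) and the C9 side chain (γ-alkylation of the C8 ketone through its 7-formyl polyanion with an E-homoallylic iodide) are added last; the C18 hydroxyl comes from O3-directed C–H silylation/oxidation of the equatorial C4 methyl group.
- Key disconnection C1–C10: ring A is closed by 6-endo-trig addition of the tertiary C10 radical (released from the C10–O bond of a redox-active oxalate) to C1 of a C3 vinyl ketone.
- Enabling feature: the ring B chair carries at C5 an equatorial C4(CH3)2–C3(=O)–C2=C1 tether next to the tertiary C10 carbinol, and a C8 dioxolane whose axial oxygen shields the axial face of C10, so a trans fusion is expected.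
- The C4–C5 bond and the C10–O bond come from anti opening of a Shi epoxide of 3-methylcyclohex-3-enone ethylene ketal by the isobutyric acid dianion (temporary γ-lactone); the epoxide is the only catalyst-set stereo-element, and C10, C3, C4 and C9 are relayed from it.
- Ring order: ring B is bought as the benzene ring of 3-methylanisole (Birch reduction); ring A is formed in the key step.

Key step: step 7

Remark: labdane numbering is used for all intermediates (C18 = equatorial C4 substituent, C19 = axial C4 methyl, C20 = C10 methyl); the facial sense of the Shi epoxidation is assumed to follow that known for 1-phenylcyclohexene.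

Step 1
Reactants: 1 3-methylanisole
Product: 2 1-methoxy-5-methylcyclohexa-1,4-diene
Conditions: Li, NH3 (l), THF, t-BuOH, −78 → −33 °C; NH4Cl
Reagents that add atoms: none
Why: Birch reduction leaves the methoxy- and methyl-bearing carbons sp2, which places the enol ether (future C8) and the C10(CH3)=C5 alkene 1,3 to each other; no stereocenter is formed.

Step 2
Reactants: 2 1-methoxy-5-methylcyclohexa-1,4-diene
Product: 3 7-methyl-1,4-dioxaspiro[4.5]dec-7-ene
Conditions: HOCH2CH2OH, PPTS (cat.), THF, 0 °C → rt
Reagents that add atoms: ethylene glycol, OCCO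
Why: Acetal exchange through kinetic C-protonation of the enol ether at C7 and capture of the oxocarbenium ion by the diol should give the dioxolane without moving the isolated C10=C5 double bond into conjugation.

Step 3
Reactants: 3 7-methyl-1,4-dioxaspiro[4.5]dec-7-ene
Product: 4 (1S,6R)-1-methyl-7-oxabicyclo[4.1.0]heptan-3-one ethylene ketal
Conditions: D-fructose-derived Shi ketone (0.3 equiv), KHSO5 (as Oxone), K2CO3, Bu4NHSO4, MeCN/DMM, aq. Na2B4O7/Na2EDTA (pH 10.5), 0 °C
Reagents that add atoms: potassium peroxymonosulfate, [K+].[O-]S(=O)(=O)OO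
Why: Shi epoxidation of the unconjugated trisubstituted alkene through the spiro transition state should, by analogy with 1-phenylcyclohexene, deliver oxygen to the face that gives the (C10 S, C5 R)-epoxide, so the catalyst sets the absolute configuration of the route.

Step 4
Reactants: 4 (1S,6R)-1-methyl-7-oxabicyclo[4.1.0]heptan-3-one ethylene ketal; 5 isobutyric acid
Product: 7 trans-fused lactone (3aR,7aS)-6,6-ethylenedioxy-3,3,7a-trimethylhexahydro-1-benzofuran-2(3H)-one, via hydroxy acid 6 (not isolated)
Conditions: 5, LiN(i-Pr)2 (2 equiv per 5), THF, 0 → 45 °C; then 4, 50 °C; aq. citric acid; then PPTS (cat.), benzene, 4 Å MS, 45 °C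
Reagents that add atoms: none
Why: The carboxylic acid dianion should open the trisubstituted epoxide by SN2 attack at the less substituted carbon C5 with inversion (trans-diaxial opening), which forms the C4–C5 bond and sets C5 from the epoxide; the gem-dimethyl γ-hydroxy acid then lactonises onto the tertiary C10 hydroxyl to give a temporary ring.

Step 5
Reactants: 7 trans-fused lactone
Product: 8 4-[(7S,8R)-7-hydroxy-7-methyl-1,4-dioxaspiro[4.5]decan-8-yl]-4-methylpent-1-en-3-one
Conditions: vinyl bromide, t-BuLi (2 equiv), Et2O, −78 °C; then 7, THF, −78 °C; AcOH, −78 °C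
Reagents that add atoms: vinyllithium, [Li]C=C (made in the flask from vinyl bromide, C=CBr)
Why: Addition of one equivalent of the organolithium to the hindered α,α-disubstituted γ-lactone should stop at the lithium lactolate, which gives the hydroxy vinyl ketone only on protonation and so avoids double addition; no stereocenter is touched.

Step 6
Reactants: 8 hydroxy vinyl ketone
Product: 9 N-phthalimidoyl oxalate of the tertiary alcohol 8
Conditions: ClC(O)C(O)O–NPhth (freshly made from N-hydroxyphthalimide and oxalyl chloride), Et3N, DMAP (cat.), CH2Cl2, −20 → 0 °C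
Reagents that add atoms: N-phthalimidoyl chlorooxalate, ClC(=O)C(=O)ON1C(=O)c2ccccc2C1=O
Why: O-acylation of the tertiary C10 alcohol by the acid chloride (nucleophilic catalysis) turns the C10–O bond into a redox-active oxalate; no stereocenter is touched.

Step 7
Reactants: 9 N-phthalimidoyl oxalate
Product: 10 (5S,10S)-8,8-ethylenedioxy-4,4,10-trimethyl-trans-decalin-3-one
Conditions: Ru(bpy)3(PF6)2 (1.5 mol %), Hantzsch ester (1.5 equiv), i-Pr2NEt·HBF4 (1 equiv), THF/CH2Cl2 (0.01 M), blue LEDs, rt
Reagents that add atoms: none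
Why: Single-electron reduction of the N-acyloxyphthalimide by the photoreduced ruthenium catalyst cleaves the N–O bond, two losses of CO2 give the tertiary C10 radical, this adds 6-endo-trig to C1 of the vinyl ketone (closing ring A through the C1–C10 bond), and the α-keto radical at C2 is reduced by the Hantzsch ester. The closest known reaction type is the visible-light photoredox fragmentation of tert-alkyl N-phthalimidoyl oxalates with Giese addition of the tertiary radical to an enone, run here intramolecularly. The new quaternary stereocenter C10 is controlled by C5: in the chair–chair transition state the C5 tether is equatorial and the C1–C10 bond forms equatorially, so the C10 methyl becomes axial and the ring fusion trans. The step needs 6-endo over 5-exo closure, secured by the polarity match between the nucleophilic tertiary radical and the terminal β-carbon of the enone, and trans over cis fusion, secured by the axial oxygen of the C8 dioxolane, which is 1,3-diaxial to the axial face of C10. High dilution and the gem-dimethyl group at C4 should favour ring closure over premature hydrogen-atom transfer to the open-chain radical.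

Step 8
Reactants: 10 trans-decalin-3-one
Product: 11 (3R,5S,10S)-8,8-ethylenedioxy-4,4,10-trimethyl-trans-decalin-3-ol
Conditions: NaBH4, MeOH/CH2Cl2, −20 °C
Reagents that add atoms: none
Why: Hydride reduction of the 4,4-dimethyl-3-ketone should occur by axial attack on the face away from the axial C4 and C10 methyl groups (substrate control), giving the equatorial 3R alcohol.

Step 9
Reactants: 11 trans-decalin-3-ol
Product: 14 (3R,4S,5S,10S)-8,8-ethylenedioxy-4-(hydroxymethyl)-4,10-dimethyl-trans-decalin-3-ol, via silyl ether 12 (not isolated), via oxasilolane 13 (not isolated)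
Conditions: Et2SiH2, [Ir(cod)OMe]2 (cat.), THF, rt; then [Ir(cod)OMe]2, 3,4,7,8-tetramethyl-1,10-phenanthroline, norbornene, THF, 100 °C; then H2O2, KHCO3, MeOH/THF, 50 °C
Reagents that add atoms: hydrogen peroxide, OO
Why: Hydroxyl-directed iridium-catalysed γ-C–H silylation of the (hydrido)silyl ether followed by Tamao–Fleming oxidation should functionalise the equatorial C4 methyl, which alone can form an unstrained oxasilolane with the equatorial O3, so the C4 stereocenter (S) is set by the C3 alcohol.

Step 10
Reactants: 14 1,3-diol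
Product: 15 18-O-tert-butyldimethylsilyl ether of 14
Conditions: TBSCl (1.1 equiv), imidazole, CH2Cl2, 0 °C
Reagents that add atoms: tert-butyldimethylsilyl chloride, CC(C)(C)[Si](C)(C)Cl
Why: Silylation should select the primary C18 hydroxyl over the hindered secondary C3 hydroxyl next to the quaternary carbon; no stereocenter is touched.

Step 11
Reactants: 15 silyl ether ketal
Product: 16 (3R,4S,5S,10S)-3-hydroxy-4-[(tert-butyldimethylsilyloxy)methyl]-4,10-dimethyl-trans-decalin-8-one
Conditions: PPTS, THF/H2O, 50 °C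
Reagents that add atoms: water, O
Why: Mild acid-catalysed acetal hydrolysis should free the C8 ketone while the hindered primary silyl ether survives; no stereocenter is touched.

Step 12
Reactants: 16 C8 ketone
Product: 17 7-(hydroxymethylidene) derivative of 16
Conditions: HCO2Et, NaH, THF (cat. EtOH), 0 °C → rt; then K2CO3, MeOH, 0 °C; aq. NH4Cl
Reagents that add atoms: ethyl formate, CCOC=O
Why: Crossed Claisen condensation under equilibrating conditions should formylate C7, the α-carbon remote from the quaternary C10, giving the chelated enol that blocks C7 and allows polyanion formation; the brief methanolysis removes any formate at O3.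

Step 13
Reactants: 18 (E)-3-methylpent-2-en-4-yn-1-ol
Product: 19 (E)-tert-butyldimethyl[(3-methylpent-2-en-4-yn-1-yl)oxy]silane
Conditions: TBSCl, imidazole, CH2Cl2, 0 °C → rt
Reagents that add atoms: tert-butyldimethylsilyl chloride, CC(C)(C)[Si](C)(C)Cl
Why: Standard silylation of the primary allylic alcohol; the E double bond bought with 18 is kept.

Step 14
Reactants: 19 silyl enyne
Product: 20 (E)-tert-butyldimethyl[(3-methylpenta-2,4-dien-1-yl)oxy]silane
Conditions: H2 (1 atm), Pd/CaCO3 poisoned with Pb(OAc)2, quinoline, hexane, rt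
Reagents that add atoms: none
Why: Lindlar semihydrogenation should reduce the terminal alkyne to the vinyl group and leave the trisubstituted E-alkene untouched.

Step 15
Reactants: 20 silyl diene
Product: 22 (E)-5-[(tert-butyldimethylsilyl)oxy]-3-methylpent-3-en-1-ol, via alkylborane 21 (not isolated)
Conditions: 9-BBN, THF, 0 °C → rt; then NaOH, H2O2, 0 °C
Reagents that add atoms: hydrogen peroxide, OO
Why: Hydroboration with the bulky borane should add 1,2 to the monosubstituted terminal alkene (boron on the terminal carbon) much faster than to the trisubstituted alkene, and oxidation gives the primary alcohol with the E geometry retained.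

Step 16
Reactants: 22 homoallylic alcohol
Product: 23 (E)-tert-butyl[(5-iodo-3-methylpent-2-en-1-yl)oxy]dimethylsilane
Conditions: I2, PPh3, imidazole, CH2Cl2, 0 °C
Reagents that add atoms: iodine, II
Why: Appel-type iodination converts the primary alcohol into the iodide by SN2 displacement of the oxyphosphonium group.

Step 17
Reactants: 17 hydroxymethylidene ketone; 23 homoallylic iodide
Product: 25 (3R,4S,5S,9S,10R)-15,18-bis(tert-butyldimethylsilyloxy)-3-hydroxy-17-norlabd-13E-en-8-one, via formyl ketone 24 (not isolated)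
Conditions: LiN(i-Pr)2 (3.3 equiv), THF, −78 → 0 °C; 23, DMPU, 0 °C → rt; aq. NH4Cl; then NaOMe (cat.), MeOH, 45 °C
Reagents that add atoms: none
Why: γ-Alkylation of the β-keto aldehyde polyanion should take place at its most basic carbon C9 (SN2 on the primary iodide); methoxide then removes the formyl group by retro-Claisen cleavage and equilibrates C9 through the enolate to the equatorial side chain, cis to the axial C10 methyl (thermodynamic control).

Step 18
Reactants: 25 C8 ketone
Product: 26 (3R,4S,5S,9R,10S)-15,18-bis(tert-butyldimethylsilyloxy)labda-8(17),13E-dien-3-ol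
Conditions: Ph3PCH3Br, KOt-Bu, toluene, rt → 80 °C
Reagents that add atoms: methyltriphenylphosphonium bromide, C[P+](c1ccccc1)(c1ccccc1)c1ccccc1.[Br-]
Why: Wittig methylenation of the hindered C8 ketone with excess ylide should tolerate the free C3 hydroxyl as its alkoxide, and C9 is already the thermodynamic epimer, so the base should not change it.

Step 19
Reactants: 26 dienol; 27 angelic acid
Product: 28 3-O-angelate of 26
Conditions: 27, 2,4,6-trichlorobenzoyl chloride, Et3N, toluene, rt; then 26, 85 °C
Reagents that add atoms: none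
Why: Yamaguchi-type esterification through the mixed anhydride, run without a nucleophilic catalyst, should acylate the hindered C3 alcohol without Z-to-E isomerisation of the angelate; no stereocenter is touched.

Step 20
Reactants: 28 bis-silyl angelate
Product: 29 target, (3R,4S,5S,9R,10S)-3-angeloyloxylabda-8(17),13E-diene-15,18-diol
Conditions: HF·pyridine, pyridine/THF, 0 °C → rt
Reagents that add atoms: none
Why: Fluoride-mediated cleavage of both silyl ethers under buffered acidic conditions should avoid acyl migration to O18 and isomerisation of the angelate.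

**Compound list**
1 | 3-methylanisole | COc1cccc(C)c1 | starting material
2 | 1-methoxy-5-methylcyclohexa-1,4-diene | COC1=CCC=C(C)C1 | intermediate
3 | 7-methyl-1,4-dioxaspiro[4.5]dec-7-ene | CC1=CCCC2(C1)OCCO2 | intermediate
4 | (1S,6R)-1-methyl-7-oxabicyclo[4.1.0]heptan-3-one ethylene ketal | C13(OCCO3)CC[C@H]2O[C@@]2(C)C1 | intermediate
5 | isobutyric acid | CC(C)C(=O)O | starting material
6 | 2-[(7S,8R)-7-hydroxy-7-methyl-1,4-dioxaspiro[4.5]decan-8-yl]-2-methylpropanoic acid | C13(OCCO3)CC[C@H](C(C)(C)C(=O)O)[C@@](C)(O)C1 | intermediate (not isolated)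
7 | (3aR,7aS)-6,6-ethylenedioxy-3,3,7a-trimethylhexahydro-1-benzofuran-2(3H)-one (trans-fused lactone) | C13(OCCO3)CC[C@H]2[C@@](C)(OC(=O)C2(C)C)C1 | intermediate
8 | 4-[(7S,8R)-7-hydroxy-7-methyl-1,4-dioxaspiro[4.5]decan-8-yl]-4-methylpent-1-en-3-one | C13(OCCO3)CC[C@H](C(C)(C)C(=O)C=C)[C@@](C)(O)C1 | intermediate
9 | (7S,8R)-7-methyl-8-(2-methyl-3-oxopent-4-en-2-yl)-1,4-dioxaspiro[4.5]decan-7-yl N-phthalimidoyl oxalate | C13(OCCO3)CC[C@H](C(C)(C)C(=O)C=C)[C@@](C)(OC(=O)C(=O)ON2C(=O)c4ccccc4C2=O)C1 | intermediate
10 | (5S,10S)-8,8-ethylenedioxy-4,4,10-trimethyl-trans-decalin-3-one | C13(OCCO3)CC[C@H]2[C@@](C)(CCC(=O)C2(C)C)C1 | intermediate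
11 | (3R,5S,10S)-8,8-ethylenedioxy-4,4,10-trimethyl-trans-decalin-3-ol (equatorial OH) | C13(OCCO3)CC[C@H]2[C@@](C)(CC[C@@H](O)C2(C)C)C1 | intermediate
12 | diethyl(hydrido)silyl ether of 11 | C13(OCCO3)CC[C@H]2[C@@](C)(CC[C@@H](O[SiH](CC)CC)C2(C)C)C1 | intermediate (not isolated)
13 | oxasilolane bridging O3 and C18 through SiEt2 | C13(OCCO3)CC[C@H]2[C@@](C)(CC[C@H]4O[Si](CC)(CC)C[C@@]42C)C1 | intermediate (not isolated)
14 | (3R,4S,5S,10S)-8,8-ethylenedioxy-4-(hydroxymethyl)-4,10-dimethyl-trans-decalin-3-ol (CH2OH equatorial) | C13(OCCO3)CC[C@H]2[C@@](C)(CC[C@@H](O)[C@]2(C)CO)C1 | intermediate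
15 | 18-O-tert-butyldimethylsilyl ether of 14 | C13(OCCO3)CC[C@H]2[C@@](C)(CC[C@@H](O)[C@]2(C)CO[Si](C)(C)C(C)(C)C)C1 | intermediate
16 | (3R,4S,5S,10S)-3-hydroxy-4-[(tert-butyldimethylsilyloxy)methyl]-4,10-dimethyl-trans-decalin-8-one | O=C1CC[C@H]2[C@@](C)(CC[C@@H](O)[C@]2(C)CO[Si](C)(C)C(C)(C)C)C1 | intermediate
17 | 7-(hydroxymethylidene) derivative of 16 (chelated Z enol) | O=C1/C(=C\O)C[C@H]2[C@@](C)(CC[C@@H](O)[C@]2(C)CO[Si](C)(C)C(C)(C)C)C1 | intermediate
18 | (E)-3-methylpent-2-en-4-yn-1-ol | C#C/C(C)=C/CO | starting material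
19 | (E)-tert-butyldimethyl[(3-methylpent-2-en-4-yn-1-yl)oxy]silane | C#C/C(C)=C/CO[Si](C)(C)C(C)(C)C | intermediate
20 | (E)-tert-butyldimethyl[(3-methylpenta-2,4-dien-1-yl)oxy]silane | C=C/C(C)=C/CO[Si](C)(C)C(C)(C)C | intermediate
21 | B-[(E)-5-(tert-butyldimethylsilyloxy)-3-methylpent-3-en-1-yl]-9-borabicyclo[3.3.1]nonane | C1CC2CCCC(C1)B2CC/C(C)=C/CO[Si](C)(C)C(C)(C)C | intermediate (not isolated)
22 | (E)-5-[(tert-butyldimethylsilyl)oxy]-3-methylpent-3-en-1-ol | OCC/C(C)=C/CO[Si](C)(C)C(C)(C)C | intermediate
23 | (E)-tert-butyl[(5-iodo-3-methylpent-2-en-1-yl)oxy]dimethylsilane | ICC/C(C)=C/CO[Si](C)(C)C(C)(C)C | intermediate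
24 | 9-alkylated 7-(hydroxymethylidene) ketone (C9 epimers) | O=C1/C(=C\O)C[C@H]2[C@@](C)(CC[C@@H](O)[C@]2(C)CO[Si](C)(C)C(C)(C)C)C1CC/C(C)=C/CO[Si](C)(C)C(C)(C)C | intermediate (not isolated)
25 | (3R,4S,5S,9S,10R)-15,18-bis(tert-butyldimethylsilyloxy)-3-hydroxy-17-norlabd-13E-en-8-one | O=C1CC[C@H]2[C@@](C)(CC[C@@H](O)[C@]2(C)CO[Si](C)(C)C(C)(C)C)[C@@H]1CC/C(C)=C/CO[Si](C)(C)C(C)(C)C | intermediate
26 | (3R,4S,5S,9R,10S)-15,18-bis(tert-butyldimethylsilyloxy)labda-8(17),13E-dien-3-ol | C=C1CC[C@H]2[C@@](C)(CC[C@@H](O)[C@]2(C)CO[Si](C)(C)C(C)(C)C)[C@@H]1CC/C(C)=C/CO[Si](C)(C)C(C)(C)C | intermediate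
27 | angelic acid, (Z)-2-methylbut-2-enoic acid | C/C=C(/C)C(=O)O | starting material
28 | 3-O-angelate of 26 | C=C1CC[C@H]2[C@@](C)(CC[C@@H](OC(=O)/C(C)=C\C)[C@]2(C)CO[Si](C)(C)C(C)(C)C)[C@@H]1CC/C(C)=C/CO[Si](C)(C)C(C)(C)C | intermediate
29 | (3R,4S,5S,9R,10S)-3-angeloyloxylabda-8(17),13E-diene-15,18-diol (CNP0118197.1) | C=C1CC[C@H]2[C@@](C)(CC[C@@H](OC(=O)/C(C)=C\C)[C@]2(C)CO)[C@@H]1CC/C(C)=C/CO | target

Total step count: 20. Longest linear sequence: 16 steps (steps 1–12 and 17–20); the side-chain iodide 23 takes steps 13–16.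

**Steps most likely to fail**

Step 7. The tertiary radical may be quenched by hydrogen-atom transfer before it cyclises, the oxalate may be lost by hydrolysis before it fragments, and the trans selectivity of the ring fusion may erode. The fallback generates the same radical from an alkene. From 8, anti-elimination of the tertiary alcohol (SOCl2, pyridine, CH2Cl2, −10 °C; the C5 hydrogen is syn to the hydroxyl and cannot take part) should give mainly the exocyclic alkene 4-methyl-4-[(8S)-7-methylidene-1,4-dioxaspiro[4.5]decan-8-yl]pent-1-en-3-one F1, with some of the endocyclic isomer 4-methyl-4-[(8S)-7-methyl-1,4-dioxaspiro[4.5]dec-6-en-8-yl]pent-1-en-3-one F2. Both would be cyclised without separation by hydrogen-atom transfer from an iron hydride (Fe(acac)3, PhSiH3, EtOH/ethylene glycol, 60 °C), which gives the same C10 radical without a strong hydrogen-atom donor present and returns to the route at 10.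

Step 4. Deprotonation of the epoxide (isomerisation to an allylic alcohol) may outrun SN2 opening by the hindered tertiary carbanion. The fallback uses the smaller, more nucleophilic anion of isobutyronitrile. From 4, LiC(CH3)2CN (isobutyronitrile, LiN(i-Pr)2, THF, 0 → 50 °C) should give the trans hydroxy nitrile 2-[(7S,8R)-7-hydroxy-7-methyl-1,4-dioxaspiro[4.5]decan-8-yl]-2-methylpropanenitrile F3. Reduction with i-Bu2AlH (toluene, −78 °C) and mild aqueous acid would give the hydroxy aldehyde 2-[(7S,8R)-7-hydroxy-7-methyl-1,4-dioxaspiro[4.5]decan-8-yl]-2-methylpropanal F4, and vinylmagnesium bromide the allylic alcohol 4-[(7S,8R)-7-hydroxy-7-methyl-1,4-dioxaspiro[4.5]decan-8-yl]-4-methylpent-1-en-3-ol F5 (both carbinol epimers). Oxidation of the allylic alcohol with MnO2 returns to the route at 8.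

Step 17. E2 elimination of the homoallylic iodide (its β-hydrogens are allylic) and incomplete alkylation at the neopentyl-type C9 carbanion may prevail. The fallback builds the side chain stepwise from a masked 3-oxobutyl group. From 17, the polyanion would be alkylated with 2-(2-iodoethyl)-2-methyl-1,3-dioxolane to the 9-alkylated hydroxymethylidene ketone F6, which is deformylated and equilibrated (NaOMe, MeOH) to the 9-(3,3-ethylenedioxybutyl) C8 ketone F7. Wittig methylenation would give the 8(17)-alkene F8, acetal hydrolysis (PPTS, THF/H2O) the side-chain methyl ketone F9, and Horner–Wadsworth–Emmons olefination with triethyl phosphonoacetate (NaH, THF) the ethyl (E)-enoate F10, from which the Z isomer is to be removed. Reduction with i-Bu2AlH would give (3R,4S,5S,9R,10S)-18-(tert-butyldimethylsilyloxy)labda-8(17),13E-diene-3,15-diol F11, and selective silylation of its primary allylic hydroxyl (TBSCl, imidazole) returns to the route at 26.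

Further compounds
F1 | step 7 | 4-methyl-4-[(8S)-7-methylidene-1,4-dioxaspiro[4.5]decan-8-yl]pent-1-en-3-one | C13(OCCO3)CC[C@H](C(C)(C)C(=O)C=C)C(=C)C1
F2 | step 7 | 4-methyl-4-[(8S)-7-methyl-1,4-dioxaspiro[4.5]dec-6-en-8-yl]pent-1-en-3-one | C13(OCCO3)CC[C@H](C(C)(C)C(=O)C=C)C(C)=C1
F3 | step 4 | 2-[(7S,8R)-7-hydroxy-7-methyl-1,4-dioxaspiro[4.5]decan-8-yl]-2-methylpropanenitrile | C13(OCCO3)CC[C@H](C(C)(C)C#N)[C@@](C)(O)C1
F4 | step 4 | 2-[(7S,8R)-7-hydroxy-7-methyl-1,4-dioxaspiro[4.5]decan-8-yl]-2-methylpropanal | C13(OCCO3)CC[C@H](C(C)(C)C=O)[C@@](C)(O)C1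
F5 | step 4 | 4-[(7S,8R)-7-hydroxy-7-methyl-1,4-dioxaspiro[4.5]decan-8-yl]-4-methylpent-1-en-3-ol (carbinol epimers) | C13(OCCO3)CC[C@H](C(C)(C)C(O)C=C)[C@@](C)(O)C1
F6 | step 17 | 9-[2-(2-methyl-1,3-dioxolan-2-yl)ethyl]-7-(hydroxymethylidene) derivative of 16 (C9 epimers) | O=C1/C(=C\O)C[C@H]2[C@@](C)(CC[C@@H](O)[C@]2(C)CO[Si](C)(C)C(C)(C)C)C1CCC3(C)OCCO3
F7 | step 17 | (3R,4S,5S,9S,10R)-9-[2-(2-methyl-1,3-dioxolan-2-yl)ethyl]-3-hydroxy-4-[(tert-butyldimethylsilyloxy)methyl]-4,10-dimethyl-trans-decalin-8-one | O=C1CC[C@H]2[C@@](C)(CC[C@@H](O)[C@]2(C)CO[Si](C)(C)C(C)(C)C)[C@@H]1CCC3(C)OCCO3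
F8 | step 17 | 8-methylidene analogue of F7 | C=C1CC[C@H]2[C@@](C)(CC[C@@H](O)[C@]2(C)CO[Si](C)(C)C(C)(C)C)[C@@H]1CCC3(C)OCCO3
F9 | step 17 | (3R,4S,5S,9R,10S)-18-(tert-butyldimethylsilyloxy)-3-hydroxy-14,15-dinorlabd-8(17)-en-13-one | C=C1CC[C@H]2[C@@](C)(CC[C@@H](O)[C@]2(C)CO[Si](C)(C)C(C)(C)C)[C@@H]1CCC(C)=O
F10 | step 17 | ethyl (3R,4S,5S,9R,10S)-18-(tert-butyldimethylsilyloxy)-3-hydroxylabda-8(17),13E-dien-15-oate | C=C1CC[C@H]2[C@@](C)(CC[C@@H](O)[C@]2(C)CO[Si](C)(C)C(C)(C)C)[C@@H]1CC/C(C)=C/C(=O)OCC
F11 | step 17 | (3R,4S,5S,9R,10S)-18-(tert-butyldimethylsilyloxy)labda-8(17),13E-diene-3,15-diol | C=C1CC[C@H]2[C@@](C)(CC[C@@H](O)[C@]2(C)CO[Si](C)(C)C(C)(C)C)[C@@H]1CC/C(C)=C/CO
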